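Cuts, by the azulene locants of the target (C8a methyl-bearing fusion carbon, C3 carbinol, C4 acyloxy carbon, C8 ketone): the ester C–O; C6=C7 (ring-closing metathesis); C7–C8 (vinyl onto the C8 carboxyl); C4–C5 (methallylation of a C4 aldehyde); C3–isopropyl; the ring bond C8a–C1 (radical cyclisation); C2–C3 with a temporary C1–C3 bond (cyclopropanol from an ester); C3a–C8a (Michael addition).
Enabling feature: in the five-membered ring the oxygen-bearing C3 is linked through the methylenes C2 and C1 to C8a, which is alpha to the C8 carbonyl, so O–C3–C2–C1–C8a–C8=O is a 1,5-dioxygenated chain. C3 can therefore be the carbon of a cyclopropanol whose strain-driven opening puts a radical on C1 that closes onto C8a of an enol derivative of the C8 carbonyl.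
Forward order: acyclic chain (steps 1 to 5), five-membered ring by the key cyclisation, isopropyl group and C4 side chain on the cyclopentane, seven-membered ring last by metathesis, then acylation.
Stereochemistry: C3a by amine-catalysed Michael addition; C8a from C3a by allylic strain in the key step (the two future ring tethers become trans, hence the trans fusion); C3 by addition anti to the C3a substituent; C4 by chelation-controlled allylation.

Key step: step 6

Remark: the configuration at the methyl-bearing carbon of the acyclic intermediates is drawn as formed in step 2 but is of no consequence, because this carbon becomes trigonal before the cyclisation; vinyllithium is taken as a titrated stock solution in THF.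

Step 1
Reactants: 1 2-(benzyloxy)acetaldehyde; 2 nitromethane
Product: 4 (E)-3-(benzyloxy)-1-nitroprop-1-ene, via nitro alcohol 3 (not isolated)
Conditions: Et3N (cat.), MeNO2, 0 °C to rt; then MsCl, Et3N, CH2Cl2, 0 °C
Reagents that add atoms: none
Why: Henry addition followed by mesylation and E1cB elimination should give the conjugated nitroalkene as its more stable (E) isomer.

Step 2
Reactants: 4 (E)-3-(benzyloxy)-1-nitroprop-1-ene; 5 propanal
Product: 6 (2R,3R)-3-[(benzyloxy)methyl]-2-methyl-4-nitrobutanal
Conditions: (S)-2-[diphenyl(trimethylsilyloxy)methyl]pyrrolidine (10 mol %), 4-nitrophenol (10 mol %), toluene, 0 °C to rt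
Reagents that add atoms: none
Why: Enamine-catalysed asymmetric Michael addition, in which the (E)-enamine is shielded on one face by the diarylsiloxymethyl group and adds to the nitroalkene through an open synclinal transition state, setting the C3a centre under catalyst control.

Step 3
Reactants: 6 (2R,3R)-3-[(benzyloxy)methyl]-2-methyl-4-nitrobutanal
Product: 8 tert-butyl (2R,3R)-3-[(benzyloxy)methyl]-2-methyl-4-nitrobutanoate, via carboxylic acid 7 (not isolated)
Conditions: NaClO2, NaH2PO4, 2-methylbut-2-ene, t-BuOH/H2O, 0 °C to rt; then tert-butyl 2,2,2-trichloroacetimidate, BF3·OEt2 (cat.), CH2Cl2/cyclohexane, rt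
Reagents that add atoms: sodium chlorite, [Na+].[O-]Cl=O; tert-butyl 2,2,2-trichloroacetimidate, CC(C)(C)OC(=N)C(Cl)(Cl)Cl
Why: Pinnick oxidation and acid-catalysed tert-butylation by the imidate give an ester that is enolisable but inert in the later Kulinkovich step.

Step 4
Reactants: 8 tert-butyl (2R,3R)-3-[(benzyloxy)methyl]-2-methyl-4-nitrobutanoate
Product: 10 4-tert-butyl 1-methyl (2S,3R)-2-[(benzyloxy)methyl]-3-methylbutanedioate, via carboxylic acid 9 (not isolated)
Conditions: NaNO2, AcOH, DMSO, 35 °C; then TMSCHN2, MeOH/toluene, 0 °C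
Reagents that add atoms: sodium nitrite, [Na+].[O-]N=O; water, O; (trimethylsilyl)diazomethane, C[Si](C)(C)C=[N+]=[N-]
Why: Nef-type oxidation of the primary nitroalkane to the acid (nitrosation to the nitrolic acid and its breakdown) leaves the neighbouring stereocentre untouched, and the acid is methylated under neutral conditions.

Step 5
Reactants: 10 4-tert-butyl 1-methyl (2S,3R)-2-[(benzyloxy)methyl]-3-methylbutanedioate
Product: 11 tert-butyl (2R,3S)-4-(benzyloxy)-3-(1-hydroxycyclopropyl)-2-methylbutanoate
Conditions: EtMgBr (3 equiv, slow addition), Ti(OiPr)4 (0.3 equiv), THF, 0 °C; aq. NH4Cl at 0 °C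
Reagents that add atoms: ethylmagnesium bromide, CC[Mg]Br
Why: Kulinkovich cyclopropanation, in which the titanacyclopropane acts as a 1,2-dicarbanion on the methyl ester only, the bulky tert-butyl ester being unreactive.

Step 6
Reactants: 11 tert-butyl (2R,3S)-4-(benzyloxy)-3-(1-hydroxycyclopropyl)-2-methylbutanoate
Product: 13 tert-butyl (1S,2S)-2-[(benzyloxy)methyl]-1-methyl-3-oxocyclopentane-1-carboxylate, via silyl ketene acetal 12 (not isolated)
Conditions: LiN(iPr)2 (2.2 equiv), THF, −78 °C; TBSCl (1.1 equiv), DMPU, −78 to −20 °C; cold pH 7 buffer work-up; then manganese tris(pyridine-2-carboxylate) (2.5 equiv), DMF, 0 °C to rt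
Reagents that add atoms: none
Why: Proposed new method: the free cyclopropanol binds trivalent manganese as an alkoxide and inner-sphere electron transfer opens the strained ring to the primary β-keto radical at C1, which attacks the fully substituted carbon C8a of the silyl ketene acetal in a 5-exo-trig closure of the five-membered ring, after which a second equivalent of oxidant converts the α,α-dioxy radical into a cation that loses the silyl group to return the ester. The closest known reaction type is the addition of cyclopropanol-derived β-keto radicals, generated with the same manganese salt, to ketone silyl enol ethers, together with 5-exo cyclisations of such radicals onto alkenes; the new element is an ester-derived ketene acetal as intramolecular acceptor forming a quaternary carbon. The only new stereocentre, C8a, is controlled by C3a through allylic 1,3-strain: H-3a eclipses the oxygen-substituted terminus of the ketene acetal, the radical chain and the benzyloxymethyl group lie on opposite faces, and bond formation on the face of the chain places the ester trans to the benzyloxymethyl group (the future trans ring fusion). The step needs 5-exo over 6-endo regioselectivity, which the doubly oxygenated, hindered acetal carbon and the stability of the dioxy radical secure, and it needs oxidation of the cyclopropanol in preference to the ketene acetal, which the alkoxide-bound pathway of this mild oxidant should provide.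

Step 7
Reactants: 13 tert-butyl (1S,2S)-2-[(benzyloxy)methyl]-1-methyl-3-oxocyclopentane-1-carboxylate
Product: 14 (1S,2S)-2-[(benzyloxy)methyl]-1-methyl-3-oxocyclopentane-1-carboxylic acid
Conditions: CF3CO2H, CH2Cl2, 0 °C
Reagents that add atoms: none
Why: Acidolysis of the tert-butyl ester (E1 loss of isobutene) frees the acid for the late ketone synthesis at a stage where no acid-labile tertiary alcohol is present.

Step 8
Reactants: 14 (1S,2S)-2-[(benzyloxy)methyl]-1-methyl-3-oxocyclopentane-1-carboxylic acid
Product: 15 (1S,2S,3R)-2-[(benzyloxy)methyl]-3-hydroxy-1-methyl-3-(propan-2-yl)cyclopentane-1-carboxylic acid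
Conditions: iPrMgCl (3.5 equiv), LaCl3·2LiCl (30 mol %), THF, −20 to 0 °C
Reagents that add atoms: isopropylmagnesium chloride, CC(C)[Mg]Cl
Why: Lanthanum-promoted Grignard 1,2-addition to the ketone of the magnesium carboxylate, in which the nucleophile should enter trans to the adjacent benzyloxymethyl group (the face of H-3a) and so place the hydroxyl cis to the ring methyl.

Step 9
Reactants: 15 (1S,2S,3R)-2-[(benzyloxy)methyl]-3-hydroxy-1-methyl-3-(propan-2-yl)cyclopentane-1-carboxylic acid
Product: 16 (1S,2S,3R)-3-hydroxy-2-(hydroxymethyl)-1-methyl-3-(propan-2-yl)cyclopentane-1-carboxylic acid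
Conditions: H2 (1 atm), Pd/C, EtOAc, rt
Reagents that add atoms: none
Why: Catalytic hydrogenolysis of the benzyl ether is placed before any alkene is introduced.

Step 10
Reactants: 16 (1S,2S,3R)-3-hydroxy-2-(hydroxymethyl)-1-methyl-3-(propan-2-yl)cyclopentane-1-carboxylic acid
Product: 17 (1S,2R,3R)-2-formyl-3-hydroxy-1-methyl-3-(propan-2-yl)cyclopentane-1-carboxylic acid
Conditions: Dess–Martin periodinane, CH2Cl2, 0 °C to rt; used crude
Reagents that add atoms: none
Why: Hypervalent-iodine oxidation of the only oxidisable (primary) alcohol under neutral conditions, which should spare the β-hydroxy aldehyde from retro-aldol cleavage and epimerisation.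

Step 11
Reactants: 17 (1S,2R,3R)-2-formyl-3-hydroxy-1-methyl-3-(propan-2-yl)cyclopentane-1-carboxylic acid
Product: 18 (1S,2S,3R)-3-hydroxy-2-[(1S)-1-hydroxy-3-methylbut-3-en-1-yl]-1-methyl-3-(propan-2-yl)cyclopentane-1-carboxylic acid
Conditions: 3-bromo-2-methylprop-1-ene, In powder, THF/H2O (1:1), rt
Reagents that add atoms: 3-bromo-2-methylprop-1-ene, CC(=C)CBr
Why: Barbier-type indium-mediated allylation under chelation control, in which the metal bridges the aldehyde oxygen and the cis tertiary hydroxyl in a six-membered chelate and the methallyl group attacks the carbonyl face remote from the quaternary carbon, giving the (S)-carbinol at C4.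

Step 12
Reactants: 18 (1S,2S,3R)-3-hydroxy-2-[(1S)-1-hydroxy-3-methylbut-3-en-1-yl]-1-methyl-3-(propan-2-yl)cyclopentane-1-carboxylic acid
Product: 19 1-[(1S,2S,3R)-3-hydroxy-2-[(1S)-1-hydroxy-3-methylbut-3-en-1-yl]-1-methyl-3-(propan-2-yl)cyclopentyl]prop-2-en-1-one
Conditions: vinyllithium (6 equiv), THF, −78 to 0 °C; inverse quench into cold aq. NH4Cl
Reagents that add atoms: vinyllithium, [Li]C=C
Why: Ketone synthesis from a carboxylic acid with an organolithium, in which the lithium carboxylate gives a stable gem-dialkoxide that collapses to the vinyl ketone only on work-up while the two alkoxides are spectators.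

Step 13
Reactants: 19 1-[(1S,2S,3R)-3-hydroxy-2-[(1S)-1-hydroxy-3-methylbut-3-en-1-yl]-1-methyl-3-(propan-2-yl)cyclopentyl]prop-2-en-1-one
Product: 20 (3R,3aS,4S,8aS)-3,4-dihydroxy-6,8a-dimethyl-3-(propan-2-yl)-2,3,3a,4,5,8a-hexahydroazulen-8(1H)-one
Conditions: second-generation Hoveyda–Grubbs catalyst (10 mol %), toluene, 80 °C
Reagents that add atoms: none
Why: Ring-closing metathesis of the vinyl ketone with the 1,1-disubstituted alkene closes the seven-membered ring as the trisubstituted enone, and the trans arrangement of the two tethers on the cyclopentane becomes the trans ring fusion.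

Step 14
Reactants: 20 (3R,3aS,4S,8aS)-3,4-dihydroxy-6,8a-dimethyl-3-(propan-2-yl)-2,3,3a,4,5,8a-hexahydroazulen-8(1H)-one; 21 3,4,5-trimethoxybenzoyl chloride
Product: 22 (3R,3aS,4S,8aS)-3-hydroxy-6,8a-dimethyl-8-oxo-3-(propan-2-yl)-1,2,3,3a,4,5,8,8a-octahydroazulen-4-yl 3,4,5-trimethoxybenzoate
Conditions: Et3N, DMAP (cat.), CH2Cl2, 0 °C to rt
Reagents that add atoms: none
Why: Nucleophile-catalysed acylation should be selective for the secondary hydroxyl over the hindered tertiary one.

Compound list
1 | 2-(benzyloxy)acetaldehyde | O=CCOCc1ccccc1 | starting material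
2 | nitromethane | C[N+](=O)[O-] | starting material
3 | 1-(benzyloxy)-3-nitropropan-2-ol (racemic) | OC(COCc1ccccc1)C[N+](=O)[O-] | intermediate
4 | (E)-3-(benzyloxy)-1-nitroprop-1-ene | [O-][N+](=O)/C=C/COCc1ccccc1 | intermediate
5 | propanal | CCC=O | starting material
6 | (2R,3R)-3-[(benzyloxy)methyl]-2-methyl-4-nitrobutanal | O=C[C@H](C)[C@@H](COCc1ccccc1)C[N+](=O)[O-] | intermediate
7 | (2R,3R)-3-[(benzyloxy)methyl]-2-methyl-4-nitrobutanoic acid | OC(=O)[C@H](C)[C@@H](COCc1ccccc1)C[N+](=O)[O-] | intermediate
8 | tert-butyl (2R,3R)-3-[(benzyloxy)methyl]-2-methyl-4-nitrobutanoate | CC(C)(C)OC(=O)[C@H](C)[C@@H](COCc1ccccc1)C[N+](=O)[O-] | intermediate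
9 | (2S,3R)-2-[(benzyloxy)methyl]-4-tert-butoxy-3-methyl-4-oxobutanoic acid | CC(C)(C)OC(=O)[C@H](C)[C@@H](COCc1ccccc1)C(=O)O | intermediate
10 | 4-tert-butyl 1-methyl (2S,3R)-2-[(benzyloxy)methyl]-3-methylbutanedioate | CC(C)(C)OC(=O)[C@H](C)[C@@H](COCc1ccccc1)C(=O)OC | intermediate
11 | tert-butyl (2R,3S)-4-(benzyloxy)-3-(1-hydroxycyclopropyl)-2-methylbutanoate | CC(C)(C)OC(=O)[C@H](C)[C@@H](COCc1ccccc1)C1(O)CC1 | intermediate
12 | 1-[(2S)-1-(benzyloxy)-4-tert-butoxy-4-[(tert-butyldimethylsilyl)oxy]-3-methylbut-3-en-2-yl]cyclopropan-1-ol (E/Z mixture) | CC(C)(C)OC(O[Si](C)(C)C(C)(C)C)=C(C)[C@@H](COCc1ccccc1)C1(O)CC1 | intermediate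
13 | tert-butyl (1S,2S)-2-[(benzyloxy)methyl]-1-methyl-3-oxocyclopentane-1-carboxylate | CC(C)(C)OC(=O)[C@@]1(C)CCC(=O)[C@@H]1COCc2ccccc2 | intermediate
14 | (1S,2S)-2-[(benzyloxy)methyl]-1-methyl-3-oxocyclopentane-1-carboxylic acid | OC(=O)[C@@]1(C)CCC(=O)[C@@H]1COCc2ccccc2 | intermediate
15 | (1S,2S,3R)-2-[(benzyloxy)methyl]-3-hydroxy-1-methyl-3-(propan-2-yl)cyclopentane-1-carboxylic acid | OC(=O)[C@@]1(C)CC[C@@](O)(C(C)C)[C@@H]1COCc2ccccc2 | intermediate
16 | (1S,2S,3R)-3-hydroxy-2-(hydroxymethyl)-1-methyl-3-(propan-2-yl)cyclopentane-1-carboxylic acid | OC(=O)[C@@]1(C)CC[C@@](O)(C(C)C)[C@@H]1CO | intermediate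
17 | (1S,2R,3R)-2-formyl-3-hydroxy-1-methyl-3-(propan-2-yl)cyclopentane-1-carboxylic acid | OC(=O)[C@@]1(C)CC[C@@](O)(C(C)C)[C@@H]1C=O | intermediate
18 | (1S,2S,3R)-3-hydroxy-2-[(1S)-1-hydroxy-3-methylbut-3-en-1-yl]-1-methyl-3-(propan-2-yl)cyclopentane-1-carboxylic acid | OC(=O)[C@@]1(C)CC[C@@](O)(C(C)C)[C@@H]1[C@@H](O)CC(C)=C | intermediate
19 | 1-[(1S,2S,3R)-3-hydroxy-2-[(1S)-1-hydroxy-3-methylbut-3-en-1-yl]-1-methyl-3-(propan-2-yl)cyclopentyl]prop-2-en-1-one | C=CC(=O)[C@@]1(C)CC[C@@](O)(C(C)C)[C@@H]1[C@@H](O)CC(C)=C | intermediate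
20 | (3R,3aS,4S,8aS)-3,4-dihydroxy-6,8a-dimethyl-3-(propan-2-yl)-2,3,3a,4,5,8a-hexahydroazulen-8(1H)-one | O[C@H]1CC(C)=CC(=O)[C@@]2(C)CC[C@@](O)(C(C)C)[C@H]12 | intermediate
21 | 3,4,5-trimethoxybenzoyl chloride | COc1cc(C(Cl)=O)cc(OC)c1OC | starting material
22 | (3R,3aS,4S,8aS)-3-hydroxy-6,8a-dimethyl-8-oxo-3-(propan-2-yl)-1,2,3,3a,4,5,8,8a-octahydroazulen-4-yl 3,4,5-trimethoxybenzoate | COc1cc(C(=O)O[C@H]2CC(C)=CC(=O)[C@@]3(C)CC[C@@](O)(C(C)C)[C@H]23)cc(OC)c1OC | target

Total step count: 14. Longest linear sequence: 14 steps (from 1 and 2 to 22).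

Steps most likely to fail

Step 6 (Proposed new method). The ketene acetal may be protonated or oxidised by an outer-sphere path before the cyclopropanol is opened. The 5-exo attack on a fully substituted carbon is slow, so the primary radical may abstract hydrogen or be oxidised further. Facial control is lost if the strain-biased conformer is not the reactive one, and the γ-hydroxy ester may lactonise during handling. The fallback uses known chemistry for the same bond and sets out from 11. α-Bromination of its dianion (LiN(iPr)2, then CBr4, THF, −78 °C) should give the tertiary α-bromo ester tert-butyl (3S)-4-(benzyloxy)-2-bromo-3-(1-hydroxycyclopropyl)-2-methylbutanoate F1. CuI (10 mol %), 1,10-phenanthroline and K2CO3 in MeCN at 80 °C would then effect the copper-catalysed ring-opening cross-coupling of a cyclopropanol with a tertiary α-bromo ester, here intramolecular, in which the copper homoenolate and the α-ester radical are joined at copper. The fallback comes back to the route at 13.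

Step 8. Enolisation of the α-branched cyclopentanone and β-hydride reduction by the branched Grignard reagent may outrun addition. The fallback sets out from 14 and changes the nucleophile: isopropenylmagnesium bromide with CeCl3 (THF, −78 °C) has no transferable β-hydride and should give the allylic alcohol (1S,2S,3S)-2-[(benzyloxy)methyl]-3-hydroxy-1-methyl-3-(prop-1-en-2-yl)cyclopentane-1-carboxylic acid F2. Hydrogenation (H2, Pd/C, EtOAc) then saturates the alkene and cleaves the benzyl ether in one operation, and the route is rejoined at 16.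

Step 11. Facial selectivity at the aldehyde will be poor if the chelate does not form in the aqueous medium, and the β-hydroxy aldehyde may epimerise or undergo retro-aldol cleavage. The fallback sets out from 17 and replaces addition control at C4 by inversion. The epimeric carbinol (1S,2S,3R)-3-hydroxy-2-[(1R)-1-hydroxy-3-methylbut-3-en-1-yl]-1-methyl-3-(propan-2-yl)cyclopentane-1-carboxylic acid F3 is carried through the conditions of steps 12 and 13. This gives the vinyl ketone 1-[(1S,2S,3R)-3-hydroxy-2-[(1R)-1-hydroxy-3-methylbut-3-en-1-yl]-1-methyl-3-(propan-2-yl)cyclopentyl]prop-2-en-1-one F4 and then the bicyclic diol (3R,3aS,4R,8aS)-3,4-dihydroxy-6,8a-dimethyl-3-(propan-2-yl)-2,3,3a,4,5,8a-hexahydroazulen-8(1H)-one F5. Mitsunobu esterification (3,4,5-trimethoxybenzoic acid, PPh3, DIAD, THF) then installs the ester with inversion at C4 and arrives at 22, so both epimers from step 11 converge on the target.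

Further compounds
F1 | step 6 | tert-butyl (3S)-4-(benzyloxy)-2-bromo-3-(1-hydroxycyclopropyl)-2-methylbutanoate (mixture at C2) | CC(C)(C)OC(=O)C(C)(Br)[C@@H](COCc1ccccc1)C1(O)CC1
F2 | step 8 | (1S,2S,3S)-2-[(benzyloxy)methyl]-3-hydroxy-1-methyl-3-(prop-1-en-2-yl)cyclopentane-1-carboxylic acid | OC(=O)[C@@]1(C)CC[C@@](O)(C(C)=C)[C@@H]1COCc2ccccc2
F3 | step 11 | (1S,2S,3R)-3-hydroxy-2-[(1R)-1-hydroxy-3-methylbut-3-en-1-yl]-1-methyl-3-(propan-2-yl)cyclopentane-1-carboxylic acid | OC(=O)[C@@]1(C)CC[C@@](O)(C(C)C)[C@@H]1[C@H](O)CC(C)=C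
F4 | step 11 | 1-[(1S,2S,3R)-3-hydroxy-2-[(1R)-1-hydroxy-3-methylbut-3-en-1-yl]-1-methyl-3-(propan-2-yl)cyclopentyl]prop-2-en-1-one | C=CC(=O)[C@@]1(C)CC[C@@](O)(C(C)C)[C@@H]1[C@H](O)CC(C)=C
F5 | step 11 | (3R,3aS,4R,8aS)-3,4-dihydroxy-6,8a-dimethyl-3-(propan-2-yl)-2,3,3a,4,5,8a-hexahydroazulen-8(1H)-one | O[C@@H]1CC(C)=CC(=O)[C@@]2(C)CC[C@@](O)(C(C)C)[C@H]12
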